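**Retrosynthetic overview**
1. Target 22 ⇐ tri-O-benzyl ether 21 (H2) ⇐ bis-vinyl compound 19 (O3/NaBH4). Both CH2OH groups are carried as vinyl groups.
2. The dihydrobenzofuran (second ring formed) ⇐ Mitsunobu closure of the ring B phenol onto C7 with inversion. Both C7–C8 bonds ⇐ one two-directional anti-allylboration of bis-allene 14 with O-benzylvanillin 15.
3. 14 ⇐ diiodo lactone 13 (Stille). Ring A phenol is a benzyl ether and ring B phenol a silyl ether, and this difference later tells the two arms apart.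
4. Key disconnection, lactone C3–C4 (lactone = first ring formed): 13 ⇐ 11 ⇐ oxidative cross-coupling of two enolates (imide 8 + ester 3). One α-carbon acts as an enolonium-type electrophile.
5. 3 and 8 ⇐ one iodo acid 2 ⇐ dihydroferulic acid 1.

**Assumption:** the SMILES is read literally, giving a (3S,4S)-trans lactone, a (7S,8S)-anti open unit and a (2R,3S)-trans dihydrobenzofuran. Ring A is the arene on the lactone C3 benzyl group and ring B the arene on the C4 benzyl group. In each arm, C7 is the carbinol carbon, C8 the carbon bound to ring A or B, and C9 the CH2OH carbon.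

Step 1
Reactants: 1 3-(4-hydroxy-3-methoxyphenyl)propanoic acid (dihydroferulic acid)
Product: 2 3-(4-hydroxy-3-iodo-5-methoxyphenyl)propanoic acid
Conditions: NIS (1.05 equiv), TsOH·H2O (10 mol %), MeCN, 0 °C → rt
Reagents that add atoms: N-iodosuccinimide, O=C1CCC(=O)N1I
Why: Electrophilic aromatic iodination, in which the free phenol is the strongest director and its para position is blocked, so iodine enters ortho to OH; no stereocentre is formed.

Step 2
Reactants: 2 3-(4-hydroxy-3-iodo-5-methoxyphenyl)propanoic acid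
Product: 3 benzyl 3-[4-(benzyloxy)-3-iodo-5-methoxyphenyl]propanoate
Conditions: BnBr (2.3 equiv), K2CO3 (2.5 equiv), DMF, 50 °C
Reagents that add atoms: benzyl bromide, BrCc1ccccc1
Why: Williamson etherification and carboxylate alkylation in one pot give the enolisable ester partner, whose ring A phenol is masked by a group that is removed only by the final hydrogenolysis.

Step 3
Reactants: 2 3-(4-hydroxy-3-iodo-5-methoxyphenyl)propanoic acid
Product: 5 3-[4-(tert-butyldimethylsilyloxy)-3-iodo-5-methoxyphenyl]propanoic acid, via bis-silylated ester 4 (not isolated)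
Conditions: TBSCl (2.5 equiv), imidazole (5 equiv), DMF, rt; then AcOH–THF–H2O, rt
Reagents that add atoms: tert-butyldimethylsilyl chloride, CC(C)(C)[Si](C)(C)Cl
Why: Imidazole-promoted silylation covers both acidic sites, and the very labile silyl ester is hydrolysed by mild aqueous acid while the hindered aryl silyl ether survives.

Step 4
Reactants: 5 3-[4-(tert-butyldimethylsilyloxy)-3-iodo-5-methoxyphenyl]propanoic acid; 6 (R)-4-benzyl-1,3-oxazolidin-2-one
Product: 8 (4R)-4-benzyl-3-{3-[4-(tert-butyldimethylsilyloxy)-3-iodo-5-methoxyphenyl]propanoyl}-1,3-oxazolidin-2-one, via mixed pivalic anhydride 7 (not isolated)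
Conditions: PivCl (1.05 equiv), Et3N (2.5 equiv), THF, −20 °C; then LiCl (1.1 equiv), 6 (1.0 equiv), rt
Reagents that add atoms: pivaloyl chloride, CC(C)(C)C(=O)Cl (its atoms stay only in 7)
Why: Mixed-anhydride N-acylation of the Evans auxiliary, in which the oxazolidinone attacks the less hindered carbonyl of 7 and the stereocentre of 6 is carried along unchanged.

Step 5 (key step)
Reactants: 8 (4R)-4-benzyl-3-{3-[4-(tert-butyldimethylsilyloxy)-3-iodo-5-methoxyphenyl]propanoyl}-1,3-oxazolidin-2-one; 3 benzyl 3-[4-(benzyloxy)-3-iodo-5-methoxyphenyl]propanoate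
Product: 11 benzyl (3S)-4-[(4R)-4-benzyl-2-oxo-1,3-oxazolidin-3-yl]-2-[4-(benzyloxy)-3-iodo-5-methoxybenzyl]-3-[4-(tert-butyldimethylsilyloxy)-3-iodo-5-methoxybenzyl]-4-oxobutanoate (C2 epimers), via imide lithium Z-enolate 9 (not isolated), via ester lithium enolate 10 (not isolated)
Conditions: 8 (1.0 equiv) + 3 (1.5 equiv) added to LDA (2.6 equiv), THF, −78 °C, 30 min; Cu(O2CCH(C2H5)C4H9)2 (2.6 equiv), −78 °C → rt
Reagents that add atoms: lithium diisopropylamide, [Li+].CC(C)[N-]C(C)C (lithium stays only in 9 and 10)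
Why: Oxidative enolate heterocoupling, in which one-electron oxidation by divalent copper turns one enolate into an electrophilic α-carbonyl radical (an enolonium equivalent) that the other enolate captures, so two normally nucleophilic α-carbons (future lactone C3 and C4) are joined directly; mixed aggregates and unlike oxidation potentials favour the cross product, bond formation at the chelated Z-enolate 9 occurs opposite the auxiliary benzyl group and sets butanoate C3 as S, and C2 forms as a mixture that step 6 corrects.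

Step 6
Reactants: 11 benzyl (3S)-4-[(4R)-4-benzyl-2-oxo-1,3-oxazolidin-3-yl]-2-[4-(benzyloxy)-3-iodo-5-methoxybenzyl]-3-[4-(tert-butyldimethylsilyloxy)-3-iodo-5-methoxybenzyl]-4-oxobutanoate
Product: 13 (3S,4S)-3-[4-(benzyloxy)-3-iodo-5-methoxybenzyl]-4-[4-(tert-butyldimethylsilyloxy)-3-iodo-5-methoxybenzyl]oxolan-2-one, via hydroxy ester 12 (not isolated)
Conditions: NaBH4 (4 equiv), THF–H2O 4:1, 0 °C → rt; crude 12, DBU (1 equiv), toluene, 80 °C
Reagents that add atoms: none
Why: Chemoselective borohydride reduction of the imide (reductive auxiliary removal) spares the benzyl ester, the freed primary alcohol lactonises with loss of benzyl alcohol, and DBU equilibrates the only acidic stereocentre C3 to the more stable trans (3S,4S) lactone while C4 is untouched.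

Step 7
Reactants: 13 (3S,4S)-3-[4-(benzyloxy)-3-iodo-5-methoxybenzyl]-4-[4-(tert-butyldimethylsilyloxy)-3-iodo-5-methoxybenzyl]oxolan-2-one
Product: 14 (3S,4S)-3-[4-(benzyloxy)-3-methoxy-5-(propa-1,2-dienyl)benzyl]-4-[4-(tert-butyldimethylsilyloxy)-3-methoxy-5-(propa-1,2-dienyl)benzyl]oxolan-2-one
Conditions: allenyl-SnBu3 (2.6 equiv), Pd2(dba)3 (5 mol %), P(2-furyl)3 (20 mol %), DMF, 50 °C
Reagents that add atoms: allenyltributylstannane, C=C=C[Sn](CCCC)(CCCC)CCCC
Why: Double Stille coupling, in which zerovalent palladium inserts into both aryl iodides and the allenyl group is transferred from tin without rearrangement, under neutral conditions that spare the lactone, the silyl ether and the epimerisable C3.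

Step 8
Reactants: 14 (3S,4S)-3-[4-(benzyloxy)-3-methoxy-5-(propa-1,2-dienyl)benzyl]-4-[4-(tert-butyldimethylsilyloxy)-3-methoxy-5-(propa-1,2-dienyl)benzyl]oxolan-2-one; 15 4-(benzyloxy)-3-methoxybenzaldehyde
Product: 17 (3S,4S)-3-{4-(benzyloxy)-3-[(1S,2R)-1-(4-benzyloxy-3-methoxyphenyl)-1-hydroxybut-3-en-2-yl]-5-methoxybenzyl}-4-{4-(tert-butyldimethylsilyloxy)-3-[(1S,2R)-1-(4-benzyloxy-3-methoxyphenyl)-1-hydroxybut-3-en-2-yl]-5-methoxybenzyl}oxolan-2-one, via bis-allylborane 16 (not isolated)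
Conditions: (−)-Ipc2BH (crystalline, from (+)-α-pinene, 2.4 equiv), THF, 0 °C → rt, 2 h; 15 (2.6 equiv), −78 → −20 °C; 30 % H2O2, pH 7 buffer, 0 °C
Reagents that add atoms: (−)-diisopinocampheylborane, B([C@@H]1C[C@@H]2C[C@H]([C@H]1C)C2(C)C)[C@@H]1C[C@@H]2C[C@H]([C@H]1C)C2(C)C (boron and isopinocampheyl groups stay only in 16)
Why: Allene hydroboration followed by Brown-type allylboration, in which boron adds to the terminal allene carbon, 1,3-borotropic shifts funnel the allylborane to the E isomer 16, its chair Zimmerman–Traxler transition state gives the anti C7/C8 relationship, and the isopinocampheyl groups from (+)-α-pinene direct attack to the Si face of 15 (7S), so four stereocentres are set by reagent control in one operation.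

Step 9
Reactants: 17 the bis(homoallylic alcohol) silyl ether of step 8
Product: 18 (3S,4S)-3-{4-(benzyloxy)-3-[(1S,2R)-1-(4-benzyloxy-3-methoxyphenyl)-1-hydroxybut-3-en-2-yl]-5-methoxybenzyl}-4-{4-hydroxy-3-[(1S,2R)-1-(4-benzyloxy-3-methoxyphenyl)-1-hydroxybut-3-en-2-yl]-5-methoxybenzyl}oxolan-2-one
Conditions: Bu4NF (1.1 equiv), AcOH (1.1 equiv), THF, 0 °C
Reagents that add atoms: none
Why: Fluoride-induced desilylation cleaves the aryl silyl ether within minutes, and acetic acid buffers the phenoxide so that the lactone, C3 and both carbinols stay untouched.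

Step 10
Reactants: 18 the ring B phenol of step 9
Product: 19 (3S,4S)-3-{4-(benzyloxy)-3-[(1S,2R)-1-(4-benzyloxy-3-methoxyphenyl)-1-hydroxybut-3-en-2-yl]-5-methoxybenzyl}-4-{[(2R,3R)-2-(4-benzyloxy-3-methoxyphenyl)-3-ethenyl-7-methoxy-2,3-dihydro-1-benzofuran-5-yl]methyl}oxolan-2-one
Conditions: PPh3 (1.15 equiv), DIAD (1.1 equiv, slow addition), toluene, 0 °C
Reagents that add atoms: none
Why: Mitsunobu etherification, in which ring B carries the only acidic pronucleophile and its phenoxide displaces the neighbouring C7 oxyphosphonium group in a 5-exo-tet SN2 process with inversion (7S to 7R, the trans ring, which is also favoured if some ionisation occurs), whereas the ring A carbinol has no internal nucleophile because its phenol is benzylated and is returned on work-up.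

Step 11
Reactants: 19 the bis-vinyl compound of step 10
Product: 21 (3S,4S)-3-{4-(benzyloxy)-3-[(1S,2S)-1-(4-benzyloxy-3-methoxyphenyl)-1,3-dihydroxypropan-2-yl]-5-methoxybenzyl}-4-{[(2R,3S)-2-(4-benzyloxy-3-methoxyphenyl)-3-(hydroxymethyl)-7-methoxy-2,3-dihydro-1-benzofuran-5-yl]methyl}oxolan-2-one, via dialdehyde 20 (not isolated)
Conditions: O3 (titrated solution, 2.1 equiv), CH2Cl2–MeOH, −78 °C; NaBH4 (6 equiv), −78 → 0 °C
Reagents that add atoms: ozone, [O-][O+]=O
Why: Ozonolysis with reductive work-up, in which the terminal alkenes react much faster than the alkoxyarenes and borohydride added at −78 °C reduces the α-aryl aldehydes of 20 before they can epimerise at C8 or undergo retro-aldol cleavage, so no stereocentre is changed (descriptor changes are only CIP priority changes).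

Step 12
Reactants: 21 the tri-O-benzyl ether of step 11
Product: 22 (3S,4S)-3-{4-hydroxy-3-[(1S,2S)-1,3-dihydroxy-1-(4-hydroxy-3-methoxyphenyl)propan-2-yl]-5-methoxybenzyl}-4-{[(2R,3S)-2-(4-hydroxy-3-methoxyphenyl)-3-(hydroxymethyl)-7-methoxy-2,3-dihydro-1-benzofuran-5-yl]methyl}oxolan-2-one (target)
Conditions: H2 (1 atm), 10 % Pd/C, EtOAc–EtOH, rt, stopped at full debenzylation
Reagents that add atoms: none
Why: Catalytic hydrogenolysis of the three aryl benzyl ethers under neutral conditions is faster than cleavage of the secondary C7–OH or the dihydrobenzofuran C2–O bond, and it avoids the acid that would close the open unit onto the ring A phenol.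

**Compound list**
1 | 3-(4-hydroxy-3-methoxyphenyl)propanoic acid | COc1cc(CCC(=O)O)ccc1O | starting material
2 | 3-(4-hydroxy-3-iodo-5-methoxyphenyl)propanoic acid | COc1cc(CCC(=O)O)cc(I)c1O | intermediate
3 | benzyl 3-[4-(benzyloxy)-3-iodo-5-methoxyphenyl]propanoate | COc1cc(CCC(=O)OCc2ccccc2)cc(I)c1OCc1ccccc1 | intermediate
4 | tert-butyldimethylsilyl 3-[4-(tert-butyldimethylsilyloxy)-3-iodo-5-methoxyphenyl]propanoate | COc1cc(CCC(=O)O[Si](C)(C)C(C)(C)C)cc(I)c1O[Si](C)(C)C(C)(C)C | intermediate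
5 | 3-[4-(tert-butyldimethylsilyloxy)-3-iodo-5-methoxyphenyl]propanoic acid | COc1cc(CCC(=O)O)cc(I)c1O[Si](C)(C)C(C)(C)C | intermediate
6 | (R)-4-benzyl-1,3-oxazolidin-2-one | O=C1N[C@H](Cc2ccccc2)CO1 | starting material
7 | mixed anhydride of 5 and pivalic acid | COc1cc(CCC(=O)OC(=O)C(C)(C)C)cc(I)c1O[Si](C)(C)C(C)(C)C | intermediate
8 | (4R)-4-benzyl-3-{3-[4-(tert-butyldimethylsilyloxy)-3-iodo-5-methoxyphenyl]propanoyl}-1,3-oxazolidin-2-one | COc1cc(CCC(=O)N2[C@H](Cc3ccccc3)COC2=O)cc(I)c1O[Si](C)(C)C(C)(C)C | intermediate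
9 | lithium (Z)-enolate of 8 | [Li+].COc1cc(C/C=C(\[O-])N2[C@H](Cc3ccccc3)COC2=O)cc(I)c1O[Si](C)(C)C(C)(C)C | intermediate
10 | lithium enolate of 3 | [Li+].COc1cc(CC=C([O-])OCc2ccccc2)cc(I)c1OCc1ccccc1 | intermediate
11 | coupled imide ester, (3S), C2 epimers | O=C(N1[C@H](Cc2ccccc2)COC1=O)[C@@H](Cc3cc(OC)c(O[Si](C)(C)C(C)(C)C)c(I)c3)C(Cc4cc(OC)c(OCc5ccccc5)c(I)c4)C(=O)OCc6ccccc6 | intermediate
12 | benzyl (3S)-2-[4-(benzyloxy)-3-iodo-5-methoxybenzyl]-3-[4-(tert-butyldimethylsilyloxy)-3-iodo-5-methoxybenzyl]-4-hydroxybutanoate, C2 epimers | OC[C@@H](Cc1cc(OC)c(O[Si](C)(C)C(C)(C)C)c(I)c1)C(Cc2cc(OC)c(OCc3ccccc3)c(I)c2)C(=O)OCc4ccccc4 | intermediate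
13 | (3S,4S)-diiodo lactone | COc1cc(C[C@@H]2C(=O)OC[C@H]2Cc3cc(OC)c(O[Si](C)(C)C(C)(C)C)c(I)c3)cc(I)c1OCc4ccccc4 | intermediate
14 | (3S,4S)-bis(propa-1,2-dienyl) lactone | COc1cc(C[C@@H]2C(=O)OC[C@H]2Cc3cc(OC)c(O[Si](C)(C)C(C)(C)C)c(C=C=C)c3)cc(C=C=C)c1OCc4ccccc4 | intermediate
15 | 4-(benzyloxy)-3-methoxybenzaldehyde | COc1cc(C=O)ccc1OCc1ccccc1 | starting material
16 | bis[(E)-3-(diisopinocampheylboryl)prop-1-enyl] analogue of 14 | COc1cc(C[C@@H]2C(=O)OC[C@H]2Cc3cc(OC)c(O[Si](C)(C)C(C)(C)C)c(/C=C/CB([C@@H]4C[C@@H]5C[C@H]([C@H]4C)C5(C)C)[C@@H]4C[C@@H]5C[C@H]([C@H]4C)C5(C)C)c3)cc(/C=C/CB([C@@H]4C[C@@H]5C[C@H]([C@H]4C)C5(C)C)[C@@H]4C[C@@H]5C[C@H]([C@H]4C)C5(C)C)c1OCc4ccccc4 | intermediate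
17 | bis[(1S,2R)-homoallylic alcohol], ring B silyl ether | COc1cc([C@@H](O)[C@H](C=C)c2cc(C[C@@H]3C(=O)OC[C@H]3Cc4cc(OC)c(O[Si](C)(C)C(C)(C)C)c(c4)[C@@H](C=C)[C@H](O)c5ccc(OCc6ccccc6)c(OC)c5)cc(OC)c2OCc7ccccc7)ccc1OCc8ccccc8 | intermediate
18 | bis[(1S,2R)-homoallylic alcohol], free ring B phenol | COc1cc([C@@H](O)[C@H](C=C)c2cc(C[C@@H]3C(=O)OC[C@H]3Cc4cc(OC)c(O)c(c4)[C@@H](C=C)[C@H](O)c5ccc(OCc6ccccc6)c(OC)c5)cc(OC)c2OCc7ccccc7)ccc1OCc8ccccc8 | intermediate
19 | (2R,3R)-3-ethenyl-dihydrobenzofuran with open (1S,2R) arm on ring A | COc1cc([C@@H](O)[C@H](C=C)c2cc(C[C@@H]3C(=O)OC[C@H]3Cc4cc(OC)c5c(c4)[C@@H](C=C)[C@H](c6ccc(OCc7ccccc7)c(OC)c6)O5)cc(OC)c2OCc8ccccc8)ccc1OCc9ccccc9 | intermediate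
20 | dialdehyde, ring A arm (1S,2R)-1-hydroxy-3-oxopropan-2-yl, ring B arm (2R,3R)-3-formyl-dihydrobenzofuran | COc1cc([C@@H](O)[C@H](C=O)c2cc(C[C@@H]3C(=O)OC[C@H]3Cc4cc(OC)c5c(c4)[C@@H](C=O)[C@H](c6ccc(OCc7ccccc7)c(OC)c6)O5)cc(OC)c2OCc8ccccc8)ccc1OCc9ccccc9 | intermediate
21 | tri-O-benzyl ether of the target | COc1cc([C@@H](O)[C@H](CO)c2cc(C[C@@H]3C(=O)OC[C@H]3Cc4cc(OC)c5c(c4)[C@@H](CO)[C@H](c6ccc(OCc7ccccc7)c(OC)c6)O5)cc(OC)c2OCc8ccccc8)ccc1OCc9ccccc9 | intermediate
22 | CNP0186558.3 | COc1cc([C@@H](O)[C@H](CO)c2cc(C[C@@H]3C(=O)OC[C@H]3Cc3cc(OC)c4c(c3)[C@@H](CO)[C@H](c3ccc(O)c(OC)c3)O4)cc(OC)c2O)ccc1O | target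

**Total step count:** 12. **Longest linear sequence:** 11 (steps 1, 3, 4, 5, 6, 7, 8, 9, 10, 11, 12).

**Three steps most likely to fail**

Step 5. The risks are homodimers of 3 and 8, Claisen self-condensation of 10, and loss of iodine by electron transfer.
- The fallback uses a two-electron enolonium equivalent and builds the lactone stepwise. It sets out from 8 and comes back at 13.
- The sodium enolate of 8 (NaHMDS, THF, −78 °C) is alkylated by tert-butyl bromoacetate, opposite the auxiliary benzyl group. This gives tert-butyl (3S)-4-[(4R)-4-benzyl-2-oxo-1,3-oxazolidin-3-yl]-3-[4-(tert-butyldimethylsilyloxy)-3-iodo-5-methoxybenzyl]-4-oxobutanoate F1.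
- NaBH4 in THF–H2O gives tert-butyl (3S)-4-[4-(tert-butyldimethylsilyloxy)-3-iodo-5-methoxyphenyl]-3-(hydroxymethyl)butanoate F2. TFA in CH2Cl2 closes it to (4S)-4-[4-(tert-butyldimethylsilyloxy)-3-iodo-5-methoxybenzyl]oxolan-2-one F3.
- In parallel, commercial 5-iodovanillin is benzylated (BnBr, K2CO3) to 4-(benzyloxy)-3-iodo-5-methoxybenzaldehyde F4. This is reduced (NaBH4) to [4-(benzyloxy)-3-iodo-5-methoxyphenyl]methanol F5 and brominated (PBr3) to 4-(benzyloxy)-3-iodo-5-methoxybenzyl bromide F6.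
- The lithium enolate of F3 (LiHMDS, THF, −78 °C) is alkylated by F6 anti to the C4 substituent and gives 13.

Step 8. The risks are incomplete Z-to-E equilibration of the γ-aryl allylborane, lower facial selectivity than for crotyl reagents, and the need for both arms to react.
- The fallback is a catalytic hydrogen-transfer (α-aryl)allylation with alkynes as latent allenes. It sets out from 13 and comes back at 17.
- Double Sonogashira coupling of 13 with propyne (PdCl2(PPh3)2, CuI, Et3N, DMF, rt) gives (3S,4S)-3-[4-(benzyloxy)-3-methoxy-5-(prop-1-ynyl)benzyl]-4-[4-(tert-butyldimethylsilyloxy)-3-methoxy-5-(prop-1-ynyl)benzyl]oxolan-2-one F7.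
- F7 is heated at 95 °C in THF with commercial 4-(benzyloxy)-3-methoxybenzyl alcohol, H2Ru(CO)(PPh3)3, 2,4,6-triisopropylbenzenesulfonic acid, Bu4NI and a Josiphos ligand. The ligand is 1-[2-(dicyclohexylphosphino)ferrocenyl]ethyldi-tert-butylphosphine, and of its two commercial antipodes the one giving the 7S carbinol is used.
- The catalyst isomerises each alkyne to the allene, hydrometalates it to an E-allylruthenium species and adds it to the aldehyde formed in situ through a chair transition state. This gives the anti adduct 17.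

Step 10. The risk is activation of the electron-rich ring A carbinol, leading to ionisation, elimination or capture by the hydrazide.
- The fallback is an anionic closure on a leaving group while the ring A carbinol is masked by that same group. It sets out from 17 and comes back at 21.
- ClCO2Me, pyridine and DMAP convert 17 into the bis(methyl carbonate) of 17 F8.
- Bu4NF in THF frees the ring B phenoxide, which displaces the neighbouring benzylic carbonate with inversion. This gives the ring A methyl carbonate of 19 F9.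
- O3 then NaBH4, as in step 11, gives the ring A methyl carbonate of 21 F10. K2CO3 in MeOH at 0 °C removes the carbonate to give 21.

**Further compounds**
F1 | step 5 | tert-butyl (3S)-4-[(4R)-4-benzyl-2-oxo-1,3-oxazolidin-3-yl]-3-[4-(tert-butyldimethylsilyloxy)-3-iodo-5-methoxybenzyl]-4-oxobutanoate | O=C(N1[C@H](Cc2ccccc2)COC1=O)[C@H](CC(=O)OC(C)(C)C)Cc3cc(OC)c(O[Si](C)(C)C(C)(C)C)c(I)c3
F2 | step 5 | tert-butyl (3S)-4-[4-(tert-butyldimethylsilyloxy)-3-iodo-5-methoxyphenyl]-3-(hydroxymethyl)butanoate | OC[C@H](CC(=O)OC(C)(C)C)Cc1cc(OC)c(O[Si](C)(C)C(C)(C)C)c(I)c1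
F3 | step 5 | (4S)-4-[4-(tert-butyldimethylsilyloxy)-3-iodo-5-methoxybenzyl]oxolan-2-one | O=C1C[C@H](Cc2cc(OC)c(O[Si](C)(C)C(C)(C)C)c(I)c2)CO1
F4 | step 5 | 4-(benzyloxy)-3-iodo-5-methoxybenzaldehyde | COc1cc(C=O)cc(I)c1OCc1ccccc1
F5 | step 5 | [4-(benzyloxy)-3-iodo-5-methoxyphenyl]methanol | COc1cc(CO)cc(I)c1OCc1ccccc1
F6 | step 5 | 4-(benzyloxy)-3-iodo-5-methoxybenzyl bromide | COc1cc(CBr)cc(I)c1OCc1ccccc1
F7 | step 8 | (3S,4S)-3-[4-(benzyloxy)-3-methoxy-5-(prop-1-ynyl)benzyl]-4-[4-(tert-butyldimethylsilyloxy)-3-methoxy-5-(prop-1-ynyl)benzyl]oxolan-2-one | COc1cc(C[C@@H]2C(=O)OC[C@H]2Cc3cc(OC)c(O[Si](C)(C)C(C)(C)C)c(C#CC)c3)cc(C#CC)c1OCc4ccccc4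
F8 | step 10 | bis(methyl carbonate) of 17 | COc1cc([C@@H](OC(=O)OC)[C@H](C=C)c2cc(C[C@@H]3C(=O)OC[C@H]3Cc4cc(OC)c(O[Si](C)(C)C(C)(C)C)c(c4)[C@@H](C=C)[C@H](OC(=O)OC)c5ccc(OCc6ccccc6)c(OC)c5)cc(OC)c2OCc7ccccc7)ccc1OCc8ccccc8
F9 | step 10 | ring A methyl carbonate of 19 | COc1cc([C@@H](OC(=O)OC)[C@H](C=C)c2cc(C[C@@H]3C(=O)OC[C@H]3Cc4cc(OC)c5c(c4)[C@@H](C=C)[C@H](c6ccc(OCc7ccccc7)c(OC)c6)O5)cc(OC)c2OCc8ccccc8)ccc1OCc9ccccc9
F10 | step 10 | ring A methyl carbonate of 21 | COc1cc([C@@H](OC(=O)OC)[C@H](CO)c2cc(C[C@@H]3C(=O)OC[C@H]3Cc4cc(OC)c5c(c4)[C@@H](CO)[C@H](c6ccc(OCc7ccccc7)c(OC)c6)O5)cc(OC)c2OCc8ccccc8)ccc1OCc9ccccc9
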